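The closed, stirred vessel gets one charge, G, the limiting reagent, so its balance reads: G left, plus Z, plus E, plus whatever I cannot see, equals the charge.

| flask | G | remark | time |
|---|---|---|---|
| dusk | 13 mM | run made earlier |  |
| summer | 30 mM | run made earlier |  |
| flask | 20 mM |  | 5.0 h |

| run | time / h | E / % | Z / % |
|---|---|---|---|
| dusk | 0.667 | 18.2 | 17.1 |
| dusk | 1.33 | 28.1 | 14.4 |
| dusk | 2.00 | 35.9 | 11.7 |
| dusk | 3.00 | 48.1 | 9.0 |
| dusk | 4.00 | 58.5 | 8.3 |
| dusk | 5.00 | 65.1 | 8.6 |
| summer | 0.667 | 18.0 | 17.8 |
| summer | 1.33 | 27.7 | 13.7 |
| summer | 2.00 | 36.6 | 12.7 |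
| summer | 3.00 | 47.6 | 11.0 |
| summer | 4.00 | 58.8 | 7.5 |
| summer | 5.00 | 66.3 | 7.9 |

(readings scatter by 1 percentage point)

- the numbers in the tables scatter by 1 percentage point (one standard deviation)
- a reading or a percentage of Z counts all its forms, free or not

- ratio of E to Z at 40 s
- ratio of E to Z at 12 min
- ratio of E to Z at 5.0 h

The first reading comes at 0.667 h, later than both early times, so I leave those two ratios open and bracket the ratio at 5.0 h. The percentages of the two runs agree within scatter at different charges, but they show that for the range of Z they covered. I therefore carry the tested ceiling, the highest concentration of Z read in either run, 5.34 mM. The highest percentage read would give this flask 3.56 mM, less than the ceiling, so I use the same percentages here.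

Taking the higher E and the lower Z read at 5.00 h, each two standard deviations out, I estimate an upper end for the ratio of 11.6; the opposite choice gives a lower end of 5.95. The balance gives me no tighter end, since the mean readings at that time leave 26.0 % for G and the unseen. Pooling the two runs does tighten the estimate: two standard deviations of the mean put the low end for Z at 6.84 %, and the ends of the ratio at 6.65 and 9.82. The forecast, 0.3, 0.5 and 9, puts its last value inside this bracket and calls the early two “poorly bounded”.

The flask gives 0.376, 0.513 and 10.3.

    Z ⇌ E (k = 0.00291 min⁻¹)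
    G ⇌ E (K = 85.0, k = 0.00775 min⁻¹)
    G ⇌ Z (K = 0.490, k = 0.0210 min⁻¹)
    G ⇌ X (K = 1.02, k = 0.0280 min⁻¹)
    L ⇌ Z, rate k5*(cs5 - [Z]) while solid is left; crystals form when [Z] > cs5 (solubility = 7.40 mM, k = 0.178 min⁻¹)

In the flask the last ratio stands above my tightened estimate but below the wider one, with Z at 6.39 % after 5.00 h, under the low end of 6.84 % I had reckoned. At 0.500 h this flask holds 3.51 mM of Z, under the ceiling of 5.34 mM. The neighbour charged with 80 mM ends with 10.2 mM of Z, all forms counted, over the ceiling, and it holds L at 4.07 % of its charge, counted in that Z, and shows a ratio of 4.58.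

The runs stem from a simulated flask for an exercise; the scatter is artificial.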